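**Retrosynthetic overview**

- Labels: ring A is the catechol ring bonded through oxygen to the para-phenylene ring B; ring C is the catechol ring bonded through oxygen to the meta-phenylene ring D. In rings A and C, C1 is the carbon bearing the CH2CH2 bridge.
- Enabling feature: in ring C the ether carbon C5 (bonded to the ring D oxygen) is ortho to the hydroxyl-bearing carbon C4. The C4–OH is therefore carried as C4–CHO and C5 as C–F, so the formyl group activates fluoride displacement by the ring D phenoxide and is later turned into OH by peracid (Dakin-type) oxidation.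
- The seco phenol is cut at the ring B–CH2CH2–ring C bridge (9-BBN hydroboration and B-alkyl Suzuki coupling with 4-bromo-2-fluoro-6-methoxybenzaldehyde), at the ring A–O–ring B ether (SNAr on 4-fluorobenzaldehyde, then methylenation) and at the ring D–CH2CH2–ring A bridge (Wittig, hydrogenation).
- Ring order: all four benzene rings are purchased; the only ring formed is the 19-membered macrocycle, closed last, followed by CHO to OH conversion and cleavage of three methyl ethers.

Key step: step 11

Remark on the chemistry: the target has no stereocentre, and the alkene geometry of compound 7 is irrelevant because that alkene is hydrogenated in step 5.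

**Route**

Step 1
Reactants: 1 3-hydroxy-4,5-dimethoxybenzaldehyde
Product: 2 5-(hydroxymethyl)-2,3-dimethoxyphenol
Conditions: NaBH4, MeOH, 0 °C
Reagents that add atoms: none
Why: Hydride reduction of an aromatic aldehyde by borohydride is fast and leaves the phenol and the aryl methyl ethers untouched.

Step 2
Reactants: 2 5-(hydroxymethyl)-2,3-dimethoxyphenol
Product: 3 (3-hydroxy-4,5-dimethoxybenzyl)triphenylphosphonium bromide
Conditions: Ph3P·HBr, MeCN, reflux
Reagents that add atoms: triphenylphosphine hydrobromide, Br.P(c1ccccc1)(c1ccccc1)c1ccccc1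
Why: Acid-promoted benzylic substitution of the protonated alcohol by triphenylphosphine gives the Wittig salt in one operation without phenol protection.

Step 3
Reactants: 4 3-hydroxybenzaldehyde
Product: 5 3-(methoxymethoxy)benzaldehyde
Conditions: MOMCl, K2CO3, acetone, rt
Reagents that add atoms: chloromethyl methyl ether, COCCl
Why: Williamson-type O-alkylation of the phenoxide installs a MOM acetal that withstands ylides, hydrogenation, hot carbonate, borane and palladium catalysis and is removed later by dilute acid.

Step 4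
Reactants: 3 (3-hydroxy-4,5-dimethoxybenzyl)triphenylphosphonium bromide; 5 3-(methoxymethoxy)benzaldehyde
Product: 7 2,3-dimethoxy-5-{2-[3-(methoxymethoxy)phenyl]ethenyl}phenol (E/Z mixture), via phosphonium ylide phenoxide 6 (not isolated)
Conditions: KOtBu (2.3 equiv), THF, 0 °C; then 5, rt; aq NH4Cl
Reagents that add atoms: none
Why: Wittig olefination, in which two equivalents of base generate a phenoxide ylide whose oxide is meta to the ylide carbon and so does not suppress its nucleophilicity towards the aldehyde.

Step 5
Reactants: 7 2,3-dimethoxy-5-{2-[3-(methoxymethoxy)phenyl]ethenyl}phenol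
Product: 8 2,3-dimethoxy-5-{2-[3-(methoxymethoxy)phenyl]ethyl}phenol
Conditions: H2 (1 atm), 10% Pd/C, EtOAc, rt
Reagents that add atoms: none
Why: Heterogeneous catalytic hydrogenation saturates both stilbene isomers to the bibenzyl under neutral conditions that leave the MOM acetal, the aryl ethers and the phenol intact.

Step 6
Reactants: 8 2,3-dimethoxy-5-{2-[3-(methoxymethoxy)phenyl]ethyl}phenol; 9 4-fluorobenzaldehyde
Product: 10 4-(2,3-dimethoxy-5-{2-[3-(methoxymethoxy)phenyl]ethyl}phenoxy)benzaldehyde
Conditions: K2CO3, DMF, 120 °C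
Reagents that add atoms: none
Why: Nucleophilic aromatic substitution (addition–elimination) of the ring A phenoxide on the para-formyl-activated fluoroarene; the ring D oxygen is masked, so only one diaryl ether can form.

Step 7
Reactants: 10 4-(2,3-dimethoxy-5-{2-[3-(methoxymethoxy)phenyl]ethyl}phenoxy)benzaldehyde
Product: 11 1-(4-ethenylphenoxy)-2,3-dimethoxy-5-{2-[3-(methoxymethoxy)phenyl]ethyl}benzene
Conditions: Ph3PCH3Br, KOtBu, THF, 0 °C to rt
Reagents that add atoms: methyltriphenylphosphonium bromide, [Br-].C[P+](c1ccccc1)(c1ccccc1)c1ccccc1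
Why: Wittig methylenation of the aryl aldehyde with the non-stabilised ylide gives the terminal styrene needed for hydroboration.

Step 8
Reactants: 12 4-bromo-2,6-difluorobenzaldehyde
Product: 13 4-bromo-2-fluoro-6-methoxybenzaldehyde
Conditions: NaOMe (1.05 equiv), MeOH, 0 °C to rt
Reagents that add atoms: sodium methoxide, [Na+].[O-]C
Why: Nucleophilic aromatic substitution at one of two equivalent ortho-fluorines; fluoride leaves far more readily than bromide in addition–elimination, and the new methoxy group slows a second substitution.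

Step 9
Reactants: 11 1-(4-ethenylphenoxy)-2,3-dimethoxy-5-{2-[3-(methoxymethoxy)phenyl]ethyl}benzene; 13 4-bromo-2-fluoro-6-methoxybenzaldehyde
Product: 15 4-{2-[4-(2,3-dimethoxy-5-{2-[3-(methoxymethoxy)phenyl]ethyl}phenoxy)phenyl]ethyl}-2-fluoro-6-methoxybenzaldehyde, via B-alkyl-9-BBN adduct 14 (not isolated)
Conditions: 9-BBN (1.1 equiv), THF, 0 °C to rt; then aq K3PO4, 13, PdCl2(dppf) (5 mol %), DMF, 50 °C
Reagents that add atoms: none
Why: Anti-Markovnikov hydroboration of the terminal styrene followed by B-alkyl Suzuki–Miyaura coupling at the C–Br bond para to the formyl group; residual B–H is destroyed by the aqueous base before the aldehyde partner is added, and the C–F bond does not undergo oxidative addition.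

Step 10
Reactants: 15 MOM-protected seco aldehyde
Product: 16 2-fluoro-4-{2-[4-(5-{2-(3-hydroxyphenyl)ethyl}-2,3-dimethoxyphenoxy)phenyl]ethyl}-6-methoxybenzaldehyde (seco phenol)
Conditions: 3 M aq HCl, THF, 50 °C
Reagents that add atoms: none
Why: Acid-catalysed acetal hydrolysis frees the ring D phenol, while the aldehyde, the aryl fluoride, the methyl ethers and the diaryl ether are stable to dilute aqueous acid.

Step 11
Reactants: 16 seco phenol with 2-fluoro-6-methoxybenzaldehyde terminus
Product: 17 macrocyclic aryloxybenzaldehyde (19-membered ring; ring A 4,5-dimethoxy; ring C 3-methoxy-4-formyl with C5 bonded to the ring D oxygen)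
Conditions: Cs2CO3 (3 equiv), DMF, 90 °C, slow addition of 16 to a final concentration of about 2 mM
Reagents that add atoms: none
Why: The carbonate deprotonates the ring D phenol and the phenoxide adds at C5 of ring C, ipso to fluorine, to give a Meisenheimer anion whose charge is delocalised onto the oxygen of the ortho formyl group; loss of fluoride then gives the diaryl ether. The closest known reaction type is intramolecular SNAr macro-etherification of phenoxides on ortho-fluorobenzaldehydes and ortho-fluoronitroarenes. The 19-membered ring is closed end to end by forming the O(ring D)–C5(ring C) bond, the last of the four links between the arenes. No stereocentre is created. The step needs ring closure to outrun intermolecular substitution and attack at one carbon only: the substrate has a single activated C–F bond and no other leaving group, carbonate is not a competing nucleophile, and slow addition at high dilution keeps the phenoxide concentration low. The ring C methoxy group is meta to the reacting carbon, so it puts no donor density on the carbons carrying the Meisenheimer charge.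

Step 12
Reactants: 17 macrocyclic aryloxybenzaldehyde
Product: 19 macrocyclic phenol (ring C 4-hydroxy-3-methoxy with C5 bonded to the ring D oxygen; ring A 4,5-dimethoxy), via aryl formate 18 (not isolated)
Conditions: mCPBA, CH2Cl2, 0 °C to rt; aq NaHCO3/Na2S2O3 wash; then K2CO3 (cat.), MeOH, rt
Reagents that add atoms: 3-chloroperoxybenzoic acid, OOC(=O)c1cccc(Cl)c1
Why: Baeyer–Villiger (Dakin-type) oxidation, in which the Criegee adduct rearranges by migration of the electron-rich 2,6-dioxygenated aryl group in preference to hydrogen, and the resulting formate is cleaved by methanolysis.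

Step 13
Reactants: 19 macrocyclic phenol
Product: 20 CNP0511668.0 (target; rings A and C as catechols)
Conditions: BBr3 (8 equiv), CH2Cl2, −78 °C to rt, argon; MeOH then H2O at 0 °C
Reagents that add atoms: none
Why: Lewis acid demethylation, in which boron coordinates each methoxy oxygen and bromide attacks the methyl carbon; the diaryl ethers have no sp3 carbon for bromide attack and should survive.

**Compound list**

1 | 3-hydroxy-4,5-dimethoxybenzaldehyde | COc1cc(C=O)cc(O)c1OC | starting material
2 | 5-(hydroxymethyl)-2,3-dimethoxyphenol | COc1cc(CO)cc(O)c1OC | intermediate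
3 | (3-hydroxy-4,5-dimethoxybenzyl)triphenylphosphonium bromide | COc1cc(C[P+](c2ccccc2)(c2ccccc2)c2ccccc2)cc(O)c1OC.[Br-] | intermediate
4 | 3-hydroxybenzaldehyde | O=Cc1cccc(O)c1 | starting material
5 | 3-(methoxymethoxy)benzaldehyde | COCOc1cccc(C=O)c1 | intermediate
6 | potassium 2,3-dimethoxy-5-[(triphenylphosphoranylidene)methyl]phenolate (ylide phenoxide) | COc1cc(C=P(c2ccccc2)(c2ccccc2)c2ccccc2)cc([O-])c1OC.[K+] | intermediate (not isolated)
7 | 2,3-dimethoxy-5-{2-[3-(methoxymethoxy)phenyl]ethenyl}phenol (E/Z mixture) | COCOc1cccc(C=Cc2cc(O)c(OC)c(OC)c2)c1 | intermediate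
8 | 2,3-dimethoxy-5-{2-[3-(methoxymethoxy)phenyl]ethyl}phenol | COCOc1cccc(CCc2cc(O)c(OC)c(OC)c2)c1 | intermediate
9 | 4-fluorobenzaldehyde | O=Cc1ccc(F)cc1 | starting material
10 | 4-(2,3-dimethoxy-5-{2-[3-(methoxymethoxy)phenyl]ethyl}phenoxy)benzaldehyde | COCOc1cccc(CCc2cc(OC)c(OC)c(Oc3ccc(C=O)cc3)c2)c1 | intermediate
11 | 1-(4-ethenylphenoxy)-2,3-dimethoxy-5-{2-[3-(methoxymethoxy)phenyl]ethyl}benzene | COCOc1cccc(CCc2cc(OC)c(OC)c(Oc3ccc(C=C)cc3)c2)c1 | intermediate
12 | 4-bromo-2,6-difluorobenzaldehyde | O=Cc1c(F)cc(Br)cc1F | starting material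
13 | 4-bromo-2-fluoro-6-methoxybenzaldehyde | COc1cc(Br)cc(F)c1C=O | intermediate
14 | 9-{2-[4-(2,3-dimethoxy-5-{2-[3-(methoxymethoxy)phenyl]ethyl}phenoxy)phenyl]ethyl}-9-borabicyclo[3.3.1]nonane | COCOc1cccc(CCc2cc(OC)c(OC)c(Oc3ccc(CCB4C5CCCC4CCC5)cc3)c2)c1 | intermediate (not isolated)
15 | 4-{2-[4-(2,3-dimethoxy-5-{2-[3-(methoxymethoxy)phenyl]ethyl}phenoxy)phenyl]ethyl}-2-fluoro-6-methoxybenzaldehyde | COCOc1cccc(CCc2cc(OC)c(OC)c(Oc3ccc(CCc4cc(F)c(C=O)c(OC)c4)cc3)c2)c1 | intermediate
16 | 2-fluoro-4-{2-[4-(5-{2-(3-hydroxyphenyl)ethyl}-2,3-dimethoxyphenoxy)phenyl]ethyl}-6-methoxybenzaldehyde (seco phenol) | Oc1cccc(c1)CCc1cc(OC)c(OC)c(c1)Oc1ccc(CCc2cc(F)c(C=O)c(OC)c2)cc1 | intermediate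
17 | macrocyclic aryloxybenzaldehyde (19-membered; ring A 4,5-dimethoxy; ring C 3-methoxy-4-formyl) | COc1cc2cc(c1OC)Oc1ccc(cc1)CCc1cc(OC)c(C=O)c(c1)Oc1cccc(c1)CC2 | intermediate
18 | macrocyclic aryl formate (ring C 4-formyloxy-3-methoxy) | COc1cc2cc(c1OC)Oc1ccc(cc1)CCc1cc(OC)c(OC=O)c(c1)Oc1cccc(c1)CC2 | intermediate (not isolated)
19 | macrocyclic phenol (ring C 4-hydroxy-3-methoxy; ring A 4,5-dimethoxy) | COc1cc2cc(c1OC)Oc1ccc(cc1)CCc1cc(OC)c(O)c(c1)Oc1cccc(c1)CC2 | intermediate
20 | CNP0511668.0 (macrocyclic bis-catechol) | Oc1cc2cc(c1O)Oc1ccc(cc1)CCc1cc(O)c(O)c(c1)Oc1cccc(c1)CC2 | target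

**Step count and risk**

Total steps: 13. Longest linear sequence: 11 steps (1, 2, 4, 5, 6, 7, 9, 10, 11, 12, 13, from compound 1).

Steps most likely to fail:

1. Step 11. Ring closure may be outrun by intermolecular substitution (oligomer formation), or the singly formyl-activated C–F bond may react so slowly that the aldehyde degrades at the temperature required. The fallback sets out from 11 and returns at 19, with nitro replacing formyl as the activator. Commercial 5-bromo-1,3-difluoro-2-nitrobenzene F1 would be mono-methoxylated (NaOMe, MeOH, −20 °C) to 5-bromo-1-fluoro-3-methoxy-2-nitrobenzene F2. Borane 14, made from 11 as in step 9, would be coupled with F2 (PdCl2(dppf), K3PO4, DMF, 50 °C) to the MOM-protected nitro seco compound F3. Aqueous HCl in THF would free the seco nitrophenol F4. K2CO3 in DMF at room temperature and high dilution should close the ring by ortho-fluoronitroarene SNAr to the macrocyclic nitro diaryl ether F5. Hydrogenation (H2, Pd/C, EtOAc) would give the macrocyclic aniline F6. Diazotisation (NaNO2, aq H2SO4, THF, 0 °C) would give the diazonium hydrogensulfate F7, and hydrolysis with Cu2O and Cu(NO3)2 in water should give phenol 19.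

2. Step 9. The formyl group may be reduced by residual B–H, hydroxide may attack the activated C–F bond, or the alkylborane may undergo protodeboronation before transmetalation. The fallback sets out from 11 and 13 and returns at 15. Mizoroki–Heck coupling of styrene 11 with bromide 13 (Pd(OAc)2, P(o-tol)3, NaOAc, DMF, 100 °C) would give the E-stilbene aldehyde F8. Diimide reduction of the C=C bond (dipotassium azodicarboxylate, AcOH, MeOH/THF, rt) leaves the aldehyde, the C–F bond and the MOM acetal untouched and should give 15.

3. Step 12. Hydrogen migration may compete with aryl migration (carboxylic acid formation), or the peracid may attack the electron-rich trioxygenated rings. The fallback sets out from 17 and returns at 20, with deprotection placed before oxidation. BCl3 (CH2Cl2, −78 to 0 °C) would cleave only the methyl ether ortho to the formyl group through chelation, giving the macrocyclic salicylaldehyde F9. Classical Dakin oxidation of this ortho-hydroxybenzaldehyde (H2O2, aq NaOH, THF, 0 °C) would give the ring C catechol F10. BBr3 (CH2Cl2, −78 °C to rt) would then cleave the two ring A methyl ethers to give 20.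

**Further compounds**

F1 | step 11 | 5-bromo-1,3-difluoro-2-nitrobenzene | O=[N+]([O-])c1c(F)cc(Br)cc1F
F2 | step 11 | 5-bromo-1-fluoro-3-methoxy-2-nitrobenzene | COc1cc(Br)cc(F)c1[N+](=O)[O-]
F3 | step 11 | MOM-protected nitro seco compound (ring C 3-methoxy-4-nitro-5-fluoro) | COCOc1cccc(CCc2cc(OC)c(OC)c(Oc3ccc(CCc4cc(F)c([N+](=O)[O-])c(OC)c4)cc3)c2)c1
F4 | step 11 | seco nitrophenol | Oc1cccc(c1)CCc1cc(OC)c(OC)c(c1)Oc1ccc(CCc2cc(F)c([N+](=O)[O-])c(OC)c2)cc1
F5 | step 11 | macrocyclic nitro diaryl ether (ring C 3-methoxy-4-nitro) | COc1cc2cc(c1OC)Oc1ccc(cc1)CCc1cc(OC)c([N+](=O)[O-])c(c1)Oc1cccc(c1)CC2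
F6 | step 11 | macrocyclic aniline (ring C 4-amino-3-methoxy) | COc1cc2cc(c1OC)Oc1ccc(cc1)CCc1cc(OC)c(N)c(c1)Oc1cccc(c1)CC2
F7 | step 11 | macrocyclic arenediazonium hydrogensulfate | COc1cc2cc(c1OC)Oc1ccc(cc1)CCc1cc(OC)c([N+]#N)c(c1)Oc1cccc(c1)CC2.OS(=O)(=O)[O-]
F8 | step 9 | E-stilbene aldehyde (ring B–CH=CH–ring C) | COCOc1cccc(CCc2cc(OC)c(OC)c(Oc3ccc(/C=C/c4cc(F)c(C=O)c(OC)c4)cc3)c2)c1
F9 | step 12 | macrocyclic salicylaldehyde (ring C 3-hydroxy-4-formyl) | COc1cc2cc(c1OC)Oc1ccc(cc1)CCc1cc(O)c(C=O)c(c1)Oc1cccc(c1)CC2
F10 | step 12 | macrocyclic ring C catechol with ring A dimethyl ether | COc1cc2cc(c1OC)Oc1ccc(cc1)CCc1cc(O)c(O)c(c1)Oc1cccc(c1)CC2
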